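**Retrosynthetic overview**
1. The tetronic acid ring is formed last, from a (5R)-dioxolanone and the lithium enolate of ethyl propanoate (acylation at the lactone carbonyl, then lactonisation).
2. The key bond is CH2–C(Me)= beside the stereocentre, made by electrochemical Ni-catalysed decarboxylative alkenylation of the D-malic acid acetonide acid with a (Z)-2-iodotriene; the only stereocentre is bought in D-malic acid.
3. The (Z)-iodotriene comes from Stork–Zhao iodo-olefination of a (2E,4E)-dienal, which comes from two E-selective Wittig homologations of a 3-(bis-furyl)propanal, itself from a Heck reaction of 4-bromo-2-(furan-3-ylmethyl)furan with allyl alcohol.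
4. The bis-furan comes from 3-furyllithium plus 4-bromofuran-2-carbaldehyde, then deoxygenation. Ring order: both furans are bought, the temporary dioxolanone is closed on the malic branch, and the tetronic lactone is closed in the final step.

Assumption: the stereocentre is read from the SMILES as 5R and the side-chain alkenes as 2Z,4E,6E (numbered from the lactone); n-BuLi, LiN(i-Pr)2, NaN(SiMe3)2 solutions and both formyl ylides are bought.

**Route**

Step 1
Reactants: 1 3-bromofuran; 2 4-bromofuran-2-carbaldehyde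
Product: 4 (4-bromofuran-2-yl)(furan-3-yl)methanol (racemic), via furan-3-yllithium 3 (not isolated)
Conditions: n-BuLi, THF, −78 °C, 30 min; then 2, −78 °C; H2O quench
Reagents that add atoms: none
Why: Bromine–lithium exchange gives 3-furyllithium, which is configurationally and positionally stable at −78 °C and adds 1,2 to the aldehyde much faster than it exchanges with the ring bromide of 2 (organolithium carbonyl addition); the racemic carbinol centre is erased in step 2.

Step 2
Reactants: 4 (4-bromofuran-2-yl)(furan-3-yl)methanol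
Product: 5 4-bromo-2-(furan-3-ylmethyl)furan
Conditions: Et3SiH (3 equiv), CF3CO2H (5 equiv), CH2Cl2, −40 → 0 °C
Reagents that add atoms: none
Why: The carbinol ionises easily to a cation stabilised by both furans and is trapped by hydride from the silane at low temperature before the furans can oligomerise (ionic hydrogenation, Kursanov–Parnes deoxygenation).

Step 3
Reactants: 5 4-bromo-2-(furan-3-ylmethyl)furan
Product: 6 3-[5-(furan-3-ylmethyl)furan-3-yl]propanal
Conditions: allyl alcohol (2 equiv), Pd(OAc)2 (5 mol%), n-Bu4NCl, NaHCO3, DMF, 90 °C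
Reagents that add atoms: allyl alcohol, C=CCO
Why: Heck arylation at the terminal carbon of allyl alcohol, β-hydride elimination toward the carbinol and enol-to-aldehyde tautomerisation give the 3-arylpropanal directly (Heck reaction, Jeffery conditions), so no separate oxidation is needed.

Step 4
Reactants: 6 3-[5-(furan-3-ylmethyl)furan-3-yl]propanal
Product: 7 (2E)-5-[5-(furan-3-ylmethyl)furan-3-yl]-2-methylpent-2-enal
Conditions: Ph3P=C(CH3)CHO (1.2 equiv), toluene, 90 °C
Reagents that add atoms: 2-(triphenylphosphoranylidene)propanal, CC(C=O)=P(c1ccccc1)(c1ccccc1)c1ccccc1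
Why: The stabilised ylide reacts with the unhindered aliphatic aldehyde to give the E-trisubstituted enal with high selectivity (Wittig olefination), which sets the 6E alkene of the target.

Step 5
Reactants: 7 (2E)-5-[5-(furan-3-ylmethyl)furan-3-yl]-2-methylpent-2-enal
Product: 8 (2E,4E)-7-[5-(furan-3-ylmethyl)furan-3-yl]-4-methylhepta-2,4-dienal
Conditions: Ph3P=CHCHO (1.3 equiv), toluene, 90 °C
Reagents that add atoms: (triphenylphosphoranylidene)acetaldehyde, O=CC=P(c1ccccc1)(c1ccccc1)c1ccccc1
Why: A second stabilised-ylide Wittig reaction adds two carbons as an E-disubstituted alkene (sets 4E), and the weakly nucleophilic ylide used in small excess reacts only slowly with the vinylogous dienal product.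

Step 6
Reactants: 8 (2E,4E)-7-[5-(furan-3-ylmethyl)furan-3-yl]-4-methylhepta-2,4-dienal
Product: 9 2-(furan-3-ylmethyl)-4-[(3E,5E,7Z)-8-iodo-4-methylnona-3,5,7-trien-1-yl]furan
Conditions: [Ph3PEt]I, n-BuLi, THF, rt; I2, −78 °C; NaN(SiMe3)2, −20 °C; then 8, −78 → −20 °C
Reagents that add atoms: ethyltriphenylphosphonium iodide, CC[P+](c1ccccc1)(c1ccccc1)c1ccccc1.[I-]; iodine, II
Why: Stork–Zhao olefination with the α-iodo ylide made in the flask runs under kinetic control and places iodine cis to the chain, giving the (Z)-2-iodoalkene that fixes the 2Z geometry of the target before the coupling.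

Step 7
Reactants: 10 D-malic acid, (2R)-2-hydroxybutanedioic acid
Product: 11 2-[(4R)-2,2-dimethyl-5-oxo-1,3-dioxolan-4-yl]acetic acid
Conditions: 2,2-dimethoxypropane, TsOH·H2O (cat.), rt
Reagents that add atoms: 2,2-dimethoxypropane, COC(C)(C)OC
Why: Acid-catalysed transketalisation ties up only the 1,2-hydroxy acid unit as the favoured five-membered dioxolanone and leaves the β-carboxyl free (acetonide formation); the bought R stereocentre is not touched.

Step 8
Reactants: 11 2-[(4R)-2,2-dimethyl-5-oxo-1,3-dioxolan-4-yl]acetic acid; 9 2-(furan-3-ylmethyl)-4-[(3E,5E,7Z)-8-iodo-4-methylnona-3,5,7-trien-1-yl]furan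
Product: 13 (5R)-5-[(2Z,4E,6E)-9-[5-(furan-3-ylmethyl)furan-3-yl]-2,6-dimethylnona-2,4,6-trien-1-yl]-2,2-dimethyl-1,3-dioxolan-4-one, via redox-active ester 12 (not isolated)
Conditions: 11 (2 equiv), N-hydroxyphthalimide, i-PrN=C=N-i-Pr, THF, rt, 2 h; then added over 3 h to 9, NiCl2·6H2O (20 mol%), 2,2'-bipyridine (20 mol%), AgNO3 (0.3 equiv), LiCl, DMF, Mg anode, RVC cathode, constant current (ca. 3 F/mol), rt, dark
Reagents that add atoms: none
Why: Proposed new method: nickel-electrocatalytic decarboxylative alkenylation applied to a geometry-defined conjugated (Z)-2-iodotriene and a β-oxygenated dioxolanone radical, a substrate pairing not yet shown; cathodically formed zerovalent nickel–bipyridine inserts into the C–I bond of 9 with retention, the redox-active ester 12 is reduced at the silver-coated cathode (or by monovalent nickel) and loses CO2 and phthalimide anion to give the primary radical, the divalent alkenylnickel captures it and the trivalent nickel species reductively eliminates the C(sp3)–C(sp2) bond, while the stereocentre next to the radical carbon is never broken and the absence of light and triplet sensitisers protects the 2Z,4E,6E geometry; the closest known reaction type is the Ni-electrocatalytic decarboxylative alkenylation of redox-active esters with simple alkenyl halides (reductive cross-electrophile coupling).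

Step 9
Reactants: 13 (5R)-5-[(2Z,4E,6E)-9-[5-(furan-3-ylmethyl)furan-3-yl]-2,6-dimethylnona-2,4,6-trien-1-yl]-2,2-dimethyl-1,3-dioxolan-4-one
Product: 15 (5R)-5-[(2Z,4E,6E)-9-[5-(furan-3-ylmethyl)furan-3-yl]-2,6-dimethylnona-2,4,6-trien-1-yl]-4-hydroxy-3-methylfuran-2(5H)-one, via open-chain hydroxy keto ester 14 (not isolated)
Conditions: EtCO2Et (3.2 equiv), LiN(i-Pr)2 (3.0 equiv), THF, −78 °C; then 13, −78 → 23 °C; cold 1 M HCl to pH 3
Reagents that add atoms: ethyl propanoate, CCC(=O)OCC
Why: Claisen-type acylation of the ester enolate by the activated dioxolanone carbonyl releases acetone and the C5 alkoxide, which lactonises onto the ethyl ester to give the 3-methyltetronic acid (dioxolanone-to-tetronic acid annulation, Dieckmann-type ring closure); the acidic β-dicarbonyl enolate forms first, so the R centre is not deprotonated and is retained.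

**Compound list**
1 | 3-bromofuran | Brc1ccoc1 | starting material
2 | 4-bromofuran-2-carbaldehyde | O=Cc1cc(Br)co1 | starting material
3 | furan-3-yllithium (formed in the flask) | [Li]c1ccoc1 | intermediate
4 | (4-bromofuran-2-yl)(furan-3-yl)methanol, racemic | OC(c1ccoc1)c1cc(Br)co1 | intermediate
5 | 4-bromo-2-(furan-3-ylmethyl)furan | Brc1coc(Cc2ccoc2)c1 | intermediate
6 | 3-[5-(furan-3-ylmethyl)furan-3-yl]propanal | O=CCCc1coc(Cc2ccoc2)c1 | intermediate
7 | (2E)-5-[5-(furan-3-ylmethyl)furan-3-yl]-2-methylpent-2-enal | O=C/C(C)=C/CCc1coc(Cc2ccoc2)c1 | intermediate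
8 | (2E,4E)-7-[5-(furan-3-ylmethyl)furan-3-yl]-4-methylhepta-2,4-dienal | O=C/C=C/C(C)=C/CCc1coc(Cc2ccoc2)c1 | intermediate
9 | 2-(furan-3-ylmethyl)-4-[(3E,5E,7Z)-8-iodo-4-methylnona-3,5,7-trien-1-yl]furan | C/C(I)=C/C=C/C(C)=C/CCc1coc(Cc2ccoc2)c1 | intermediate
10 | D-malic acid, (2R)-2-hydroxybutanedioic acid | O[C@H](CC(=O)O)C(=O)O | starting material
11 | 2-[(4R)-2,2-dimethyl-5-oxo-1,3-dioxolan-4-yl]acetic acid | CC1(C)O[C@H](CC(=O)O)C(=O)O1 | intermediate
12 | 1,3-dioxoisoindolin-2-yl 2-[(4R)-2,2-dimethyl-5-oxo-1,3-dioxolan-4-yl]acetate (formed in the flask) | CC1(C)O[C@H](CC(=O)ON2C(=O)c3ccccc3C2=O)C(=O)O1 | intermediate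
13 | (5R)-5-[(2Z,4E,6E)-9-[5-(furan-3-ylmethyl)furan-3-yl]-2,6-dimethylnona-2,4,6-trien-1-yl]-2,2-dimethyl-1,3-dioxolan-4-one | CC1(C)O[C@H](C\C(C)=C/C=C/C(C)=C/CCc2coc(Cc3ccoc3)c2)C(=O)O1 | intermediate
14 | ethyl (4R,6Z,8E,10E)-13-[5-(furan-3-ylmethyl)furan-3-yl]-4-hydroxy-2,6,10-trimethyl-3-oxotrideca-6,8,10-trienoate (formed in the flask as its lithium salt, C2 epimers) | CCOC(=O)C(C)C(=O)[C@H](O)C\C(C)=C/C=C/C(C)=C/CCc1coc(Cc2ccoc2)c1 | intermediate
15 | (5R)-5-[(2Z,4E,6E)-9-[5-(furan-3-ylmethyl)furan-3-yl]-2,6-dimethylnona-2,4,6-trien-1-yl]-4-hydroxy-3-methylfuran-2(5H)-one | CC1=C(O)[C@@H](C\C(C)=C/C=C/C(C)=C/CCc2coc(Cc3ccoc3)c2)OC1=O | target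

**Step count**
Total: 9 steps. Longest linear sequence: 8 steps (steps 1–6, 8, 9); step 7 is a one-step side branch.

**Three steps most likely to fail**

First, step 8, the proposed new electrochemical coupling. The primary radical may add to the triene of 9 or 13 instead of being captured by nickel, the alkenylnickel may lose Z geometry, and β-alkoxide loss could open the dioxolanone. The fallback uses known chemistry, sets out from 9 and comes back at 15. Iodine–magnesium exchange of 9 with i-PrMgCl·LiCl (THF, 0 °C) gives, with retention, [(2Z,4E,6E)-9-[5-(furan-3-ylmethyl)furan-3-yl]-6-methylnona-2,4,6-trien-2-yl]magnesium chloride F1. CuBr·SMe2-catalysed opening of bought ethyl (2R)-oxirane-2-carboxylate at its CH2 terminus (THF, −40 °C) gives ethyl (2R,4Z,6E,8E)-11-[5-(furan-3-ylmethyl)furan-3-yl]-2-hydroxy-4,8-dimethylundeca-4,6,8-trienoate F2. Propanoyl chloride and pyridine give ethyl (2R,4Z,6E,8E)-11-[5-(furan-3-ylmethyl)furan-3-yl]-4,8-dimethyl-2-(propanoyloxy)undeca-4,6,8-trienoate F3. Dieckmann cyclisation with LiN(SiMe3)2 (THF, −78 → 0 °C) closes the tetronic acid 15. In this variant the stereocentre is bought in the glycidate.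

Second, step 9. The ester enolate may deprotonate C5 of the dioxolanone instead of acylating, which would racemise the centre, or lactonisation of 14 may stall. The fallback sets out from 13 and comes back at 15. Methanolysis (K2CO3, MeOH, 0 °C) gives methyl (2R,4Z,6E,8E)-11-[5-(furan-3-ylmethyl)furan-3-yl]-2-hydroxy-4,8-dimethylundeca-4,6,8-trienoate F4. Propanoyl chloride and pyridine give methyl (2R,4Z,6E,8E)-11-[5-(furan-3-ylmethyl)furan-3-yl]-4,8-dimethyl-2-(propanoyloxy)undeca-4,6,8-trienoate F5. Dieckmann cyclisation with LiN(SiMe3)2 at −78 °C gives 15.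

Third, step 3. The electron-rich 3-bromofuran may add to palladium too slowly, or give branched aldehyde. The fallback sets out from 5 and comes back at 6. Negishi coupling with bought (3-ethoxy-3-oxopropyl)zinc bromide (Pd(OAc)2, SPhos, THF, 50 °C) gives ethyl 3-[5-(furan-3-ylmethyl)furan-3-yl]propanoate F6. Half-reduction with i-Bu2AlH (CH2Cl2, −78 °C) gives 6.

**Further compounds**
F1 | step 8 | [(2Z,4E,6E)-9-[5-(furan-3-ylmethyl)furan-3-yl]-6-methylnona-2,4,6-trien-2-yl]magnesium chloride | C/C([Mg]Cl)=C/C=C/C(C)=C/CCc1coc(Cc2ccoc2)c1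
F2 | step 8 | ethyl (2R,4Z,6E,8E)-11-[5-(furan-3-ylmethyl)furan-3-yl]-2-hydroxy-4,8-dimethylundeca-4,6,8-trienoate | CCOC(=O)[C@H](O)C\C(C)=C/C=C/C(C)=C/CCc1coc(Cc2ccoc2)c1
F3 | step 8 | ethyl (2R,4Z,6E,8E)-11-[5-(furan-3-ylmethyl)furan-3-yl]-4,8-dimethyl-2-(propanoyloxy)undeca-4,6,8-trienoate | CCOC(=O)[C@H](OC(=O)CC)C\C(C)=C/C=C/C(C)=C/CCc1coc(Cc2ccoc2)c1
F4 | step 9 | methyl (2R,4Z,6E,8E)-11-[5-(furan-3-ylmethyl)furan-3-yl]-2-hydroxy-4,8-dimethylundeca-4,6,8-trienoate | COC(=O)[C@H](O)C\C(C)=C/C=C/C(C)=C/CCc1coc(Cc2ccoc2)c1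
F5 | step 9 | methyl (2R,4Z,6E,8E)-11-[5-(furan-3-ylmethyl)furan-3-yl]-4,8-dimethyl-2-(propanoyloxy)undeca-4,6,8-trienoate | COC(=O)[C@H](OC(=O)CC)C\C(C)=C/C=C/C(C)=C/CCc1coc(Cc2ccoc2)c1
F6 | step 3 | ethyl 3-[5-(furan-3-ylmethyl)furan-3-yl]propanoate | CCOC(=O)CCc1coc(Cc2ccoc2)c1
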